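**Retrosynthetic overview**

1. Numbering used: hydrindane part C1 (cyclopentane carbinol), C2, C3, C3a, C4 (ring B carbinol), C5, C6 (spiro carbon), C7, C7a; trione ring A: C6 = C1′, C2′ (C=O beside the diprenyl carbon C3′), C4′ (enol), C5′ (acyl carbon), C6′ (C=O); ring B = spiro cyclohexane, ring C = cyclopentane.
2. Late disconnections: both prenyl groups on C3′ (double C-alkylation); ring A by C-acylation of 6-methylheptane-2,4-dione (C6′–C5′) and Dieckmann closure (C2′–C3′) onto a lactone; the lactone/acid pair from a gem-diester on C6 and the axial 4-OH; the C4 methyl carbinol from a ring B ketone.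
3. Key disconnection: ring B at C4–C5 and C6–C7, from an aldehyde carbon (C4, acyl-anion equivalent), a methylenemalonate (C5=C6) and a CH2Cl group (C7).
4. Enabling feature: the oxygen on C4 and the two carbonyls on C6 (C2′, C6′) are 1,4-related (a Stetter retron) and C6 is a malonyl-type carbon, so C5–C6 can enter as a Michael acceptor whose anion then closes ring B on C7; the cis-1,3-diaxial relation of 4-OH and C2′=O lets a lactone pass the C4 configuration on to the spiro centre.
5. Ring C with C1, C3a and C7a comes from a tandem conjugate addition–aldol cyclisation of an acyclic keto-enoate; ring order C, then B, then A.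

Key step: step 7

Assumption: the sense of induction in step 2 is taken from the usual quadrant model for rhodium/BINAP conjugate additions, which assigns (R)-BINAP to delivery of the alkenyl group to the si face of C3 of enoate 3 (if the opposite sense is found, (S)-BINAP is used unchanged otherwise); β-triketones are drawn as one enol tautomer.

**Step 1**
Reactants: 1 hex-5-en-2-one; 2 methyl acrylate
Product: 3 methyl (2E)-6-oxohept-2-enoate
Conditions: second-generation Hoveyda–Grubbs catalyst (2 mol%), 2 (3 equiv), CH2Cl2, 40 °C
Reagents that add atoms: none
Why: Olefin cross-metathesis of a terminal alkene with an acrylate is reliably E-selective and leaves the ketone untouched.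

**Step 2**
Reactants: 3 methyl (2E)-6-oxohept-2-enoate; 4 (E)-2-phenylethenylboronic acid
Product: 5 methyl (1R,2S,5R)-2-hydroxy-2-methyl-5-[(E)-2-phenylethenyl]cyclopentane-1-carboxylate
Conditions: [Rh(cod)Cl]2 (2.5 mol%), (R)-BINAP (6 mol%), KOH (10 mol%), 1,4-dioxane/H2O (10:1), 90 °C
Reagents that add atoms: none
Why: Proposed new method: the alkenylrhodium species formed by transmetalation adds 1,4 to the (E)-enoate under control of the BINAP ligand (setting C3a), and the rhodium ester enolate so formed is expected to add to the tethered methyl ketone through a closed chair-like transition state before it is protonated, closing ring C (5-exo-trig aldol) with OH cis to the ester (C1 and C7a) and the styryl group trans to it; the closest known reaction type is the rhodium/BINAP-catalysed tandem conjugate addition–aldol cyclisation of boronic acids with keto-enones, extended here to an enoate acceptor.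

**Step 3**
Reactants: 5 methyl (1R,2S,5R)-2-hydroxy-2-methyl-5-[(E)-2-phenylethenyl]cyclopentane-1-carboxylate
Product: 6 (1S,2S,3R)-2-(hydroxymethyl)-1-methyl-3-[(E)-2-phenylethenyl]cyclopentan-1-ol
Conditions: LiAlH4, THF, 0 °C
Reagents that add atoms: none
Why: LiAlH4 reduces the ester to the primary alcohol without touching the disubstituted alkene or the three stereocentres.

**Step 4**
Reactants: 6 (1S,2S,3R)-2-(hydroxymethyl)-1-methyl-3-[(E)-2-phenylethenyl]cyclopentan-1-ol
Product: 7 (1S,2R,3R)-2-(chloromethyl)-1-methyl-3-[(E)-2-phenylethenyl]cyclopentan-1-ol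
Conditions: PPh3, CCl4, CH2Cl2, 0 to 25 °C
Reagents that add atoms: tetrachloromethane, ClC(Cl)(Cl)Cl
Why: The Appel reaction converts the unhindered primary alcohol into the chloride, whereas the tertiary alcohol does not form a reactive alkoxyphosphonium salt at this temperature.

**Step 5**
Reactants: 7 (1S,2R,3R)-2-(chloromethyl)-1-methyl-3-[(E)-2-phenylethenyl]cyclopentan-1-ol
Product: 9 (1S,2R,3S)-2-(chloromethyl)-3-hydroxy-3-methylcyclopentane-1-carbaldehyde, via secondary ozonide 8 (not isolated)
Conditions: O3, CH2Cl2, −78 °C; then Me2S, −78 to 25 °C
Reagents that add atoms: ozone, [O-][O+]=O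
Why: Ozonolysis with reductive work-up cleaves the only alkene to the aldehyde; the α-stereocentre C3a stays in its favoured trans arrangement and the chloride and tertiary alcohol are inert.

**Step 6**
Reactants: 10 dibenzyl malonate
Product: 11 dibenzyl 2-methylidenepropanedioate
Conditions: paraformaldehyde, Cu(OAc)2 (5 mol%), KOAc (5 mol%), AcOH, 100 °C; used at once
Reagents that add atoms: formaldehyde (as paraformaldehyde), C=O
Why: Knoevenagel-type methylenation of a malonate with formaldehyde under copper acetate/acetate catalysis is the standard preparation of methylenemalonates; the product is used fresh because it polymerises on storage.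

**Step 7**
Reactants: 9 (1S,2R,3S)-2-(chloromethyl)-3-hydroxy-3-methylcyclopentane-1-carbaldehyde; 11 dibenzyl 2-methylidenepropanedioate
Product: 13 dibenzyl (1S,3aS,7aR)-1-hydroxy-1-methyl-4-oxo-octahydroindene-6,6-dicarboxylate (trans-fused), via keto-malonate adduct 12 (not isolated)
Conditions: 3-benzyl-5-(2-hydroxyethyl)-4-methylthiazolium chloride (20 mol%), Cs2CO3 (1.5 equiv), 1,4-dioxane, 60 °C, 11 added over 4 h
Reagents that add atoms: none
Why: Proposed new method: the thiazol-2-ylidene generated from the salt adds to aldehyde 9 to give the acyl-anion equivalent, which adds 1,4 to the doubly activated acceptor 11 and forms C4–C5 (Stetter reaction); the malonate C6–H of adduct 12 is then deprotonated by Cs2CO3 and displaces the primary chloride on C7 to form C6–C7 and close ring B. The closest known reaction types are the intermolecular Stetter reaction of aliphatic aldehydes with alkylidenemalonates and the Michael-initiated ring closure of malonates onto alkyl halides, and the new element is their union in one flask with an acyl anion as the Michael donor. Ring B closes in the 6-exo-tet mode. No new stereocentre is formed (C6 carries two identical ester groups and C4 is a carbonyl carbon), and the trans ring fusion is inherited from the trans-1,2-disubstituted cyclopentane, whose only epimerisable centre C3a is expected to prefer the trans arrangement in 9, in 12 and in the trans-fused product. The step needs cross-Stetter addition in preference to acyloin formation and to carbene addition to 11, which is secured by keeping the very electrophilic 11 at low concentration, and C- rather than O-alkylation of the malonate, which is secured by the six-membered C-closure against an eight-membered O-closure.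

**Step 8**
Reactants: 13 dibenzyl (1S,3aS,7aR)-1-hydroxy-1-methyl-4-oxo-octahydroindene-6,6-dicarboxylate
Product: 15 lactone benzyl ester, via diol diester 14 (not isolated)
Conditions: MeLi (3.5 equiv), CeCl3 (3.5 equiv), THF, −78 °C; then 25 °C; aq. NH4Cl
Reagents that add atoms: methyllithium, [Li]C
Why: The weakly basic organocerium reagent adds only to the ketone (1,2-addition) and from the equatorial direction because the axial ester on C6 blocks the axial path, which sets C4 with an axial hydroxyl; the resulting alkoxide is 1,3-diaxial to that same ester and lactonises onto it, so the two ester groups on C6 become different and the spiro configuration is fixed relative to C4.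

**Step 9**
Reactants: 15 lactone benzyl ester
Product: 16 lactone acid
Conditions: H2 (1 atm), 10% Pd/C, EtOAc, 25 °C
Reagents that add atoms: none
Why: Hydrogenolysis frees the carboxylic acid under neutral conditions that leave the lactone and the tertiary alcohol alone.

**Step 10**
Reactants: 16 lactone acid; 17 6-methylheptane-2,4-dione
Product: 19 lactone triketone, via acyl imidazolide 18 (not isolated)
Conditions: 1,1′-carbonyldiimidazole, THF, 25 °C; then 17, MgCl2, Et3N, MeCN, 0 to 25 °C; dilute HCl work-up
Reagents that add atoms: none
Why: The acyl imidazolide, which cannot form a ketene and does not acylate the hindered tertiary alcohol, C-acylates the chelated magnesium enolate of the β-diketone at its central carbon (soft-enolisation C-acylation), forming the C6′–C5′ bond.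

**Step 11**
Reactants: 19 lactone triketone
Product: 20 spiro-trione lacking the prenyl groups
Conditions: LiN(iPr)2 (4.5 equiv), THF, −78 to 0 °C; then 1 M HCl
Reagents that add atoms: none
Why: Dieckmann-type Claisen condensation in which, after deprotonation of the acidic triketone and of the hydroxyl, the base removes a proton from the less hindered acetyl CH3 and this carbanion attacks the strained lactone carbonyl (six-membered ring closure) with release of the C4 alkoxide, so that the carbonyl that was held cis to O-4 becomes C2′ and the spiro configuration of the target results.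

**Step 12**
Reactants: 20 spiro-trione lacking the prenyl groups; 21 prenyl bromide
Product: 23 target CNP0198642.4, via monoprenyl dienol 22 (not isolated)
Conditions: 21 (2.4 equiv), 10% aq. KOH, 0 to 25 °C
Reagents that add atoms: none
Why: Double C-alkylation of the only ring carbon that still carries hydrogen between two carbonyls (C3′), as in the classical preparation of gem-diprenylated dearomatised acylphloroglucinols in aqueous base; no stereocentre is formed and the tertiary alcohols do not react.

**Compound list**

1 | hex-5-en-2-one | CC(=O)CCC=C | starting material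
2 | methyl acrylate | C=CC(=O)OC | starting material
3 | methyl (2E)-6-oxohept-2-enoate | COC(=O)/C=C/CCC(C)=O | intermediate
4 | (E)-2-phenylethenylboronic acid | OB(O)/C=C/c1ccccc1 | starting material
5 | methyl (1R,2S,5R)-2-hydroxy-2-methyl-5-[(E)-2-phenylethenyl]cyclopentane-1-carboxylate (OH cis, styryl trans to the ester) | COC(=O)[C@@H]1[C@H](CC[C@]1(C)O)/C=C/c1ccccc1 | intermediate
6 | (1S,2S,3R)-2-(hydroxymethyl)-1-methyl-3-[(E)-2-phenylethenyl]cyclopentan-1-ol | OC[C@@H]1[C@H](CC[C@]1(C)O)/C=C/c1ccccc1 | intermediate
7 | (1S,2R,3R)-2-(chloromethyl)-1-methyl-3-[(E)-2-phenylethenyl]cyclopentan-1-ol | ClC[C@@H]1[C@H](CC[C@]1(C)O)/C=C/c1ccccc1 | intermediate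
8 | secondary ozonide of 7 (3-cyclopentyl-5-phenyl-1,2,4-trioxolane, mixture of trioxolane diastereomers) | ClC[C@@H]1[C@H](CC[C@]1(C)O)C1OOC(O1)c1ccccc1 | intermediate (not isolated)
9 | (1S,2R,3S)-2-(chloromethyl)-3-hydroxy-3-methylcyclopentane-1-carbaldehyde (CHO trans to CH2Cl, OH cis to CH2Cl) | ClC[C@@H]1[C@H](CC[C@]1(C)O)C=O | intermediate
10 | dibenzyl malonate | O=C(CC(=O)OCc1ccccc1)OCc1ccccc1 | starting material
11 | dibenzyl 2-methylidenepropanedioate | C=C(C(=O)OCc1ccccc1)C(=O)OCc1ccccc1 | intermediate
12 | dibenzyl 2-{2-[(1S,2R,3S)-2-(chloromethyl)-3-hydroxy-3-methylcyclopentyl]-2-oxoethyl}propanedioate | ClC[C@@H]1[C@H](CC[C@]1(C)O)C(=O)CC(C(=O)OCc1ccccc1)C(=O)OCc1ccccc1 | intermediate (not isolated)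
13 | dibenzyl (1S,3aS,7aR)-1-hydroxy-1-methyl-4-oxo-octahydroindene-6,6-dicarboxylate (trans-fused) | O=C(OCc1ccccc1)C2(C(=O)OCc1ccccc1)C[C@@H]3[C@H](CC[C@]3(C)O)C(=O)C2 | intermediate
14 | dibenzyl (1S,3aS,4R,7aR)-1,4-dihydroxy-1,4-dimethyl-octahydroindene-6,6-dicarboxylate (4-OH axial) | O=C(OCc1ccccc1)C2(C(=O)OCc1ccccc1)C[C@@H]3[C@H](CC[C@]3(C)O)[C@](C)(O)C2 | intermediate (not isolated)
15 | lactone benzyl ester: γ-lactone between O-4 and the axial C6 carboxyl of 14, equatorial CO2Bn retained | O=C4[C@@]2(C[C@@H]3[C@H](CC[C@]3(C)O)[C@](C)(O4)C2)C(=O)OCc1ccccc1 | intermediate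
16 | lactone acid: as 15 with a free equatorial CO2H on C6 | O=C4[C@@]2(C[C@@H]3[C@H](CC[C@]3(C)O)[C@](C)(O4)C2)C(O)=O | intermediate
17 | 6-methylheptane-2,4-dione | CC(=O)CC(=O)CC(C)C | starting material
18 | N-acylimidazole of lactone acid 16 | O=C4[C@@]2(C[C@@H]3[C@H](CC[C@]3(C)O)[C@](C)(O4)C2)C(=O)n1ccnc1 | intermediate (not isolated)
19 | lactone triketone: 6-methylheptane-2,4-dione acylated on C3 by the C6 carboxyl of 16 (one enol tautomer drawn) | O=C4[C@@]2(C[C@@H]3[C@H](CC[C@]3(C)O)[C@](C)(O4)C2)C(=O)/C(C(C)=O)=C(/O)CC(C)C | intermediate
20 | spiro-trione lacking the prenyl groups: the target with CH2 at C3′; hydrindane part (1S,3aS,4R,7aR), C2′=O cis to 4-OH | C1C(=O)[C@@]2(C[C@@H]3[C@H](CC[C@]3(C)O)[C@](C)(O)C2)C(=O)C(C(=O)CC(C)C)=C1O | intermediate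
21 | prenyl bromide (1-bromo-3-methylbut-2-ene) | CC(C)=CCBr | starting material
22 | monoprenyl dienol: 20 with one prenyl group on C3′, drawn as the C2′ enol | CC(C)=CCC1=C(O)[C@@]2(C[C@@H]3[C@H](CC[C@]3(C)O)[C@](C)(O)C2)C(=O)C(C(=O)CC(C)C)=C1O | intermediate (not isolated)
23 | target CNP0198642.4: hydrindane part (1S,3aS,4R,7aR), spiro C6 with C2′=O (beside the diprenyl carbon) cis to 4-OH, 5′-(3-methylbutanoyl), 3′,3′-diprenyl | CC(C)=CCC1(CC=C(C)C)C(=O)[C@@]2(C[C@@H]3[C@H](CC[C@]3(C)O)[C@](C)(O)C2)C(=O)C(C(=O)CC(C)C)=C1O | target

**Step count**

Total steps: 12. Longest linear sequence: 11 (steps 1–5 and 7–12; step 6 is a one-step side branch).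

**Steps most likely to fail, with fallbacks**

1. Step 7 (proposed new method). The carbene may be consumed by conjugate addition to 11, with oligomerisation of 11. The base may also trigger enolate cyclopropanation of 9 (3-exo-tet loss of chloride), or epimerisation at C3a followed by closure to the cis-fused ring. The fallback separates the two bond formations and changes the activation mode from a polar acyl anion to an acyl radical. It sets out from 9 and 11: decatungstate-photocatalysed hydroacylation ((n-Bu4N)4[W10O32] 2 mol%, MeCN, 390 nm, 25 °C, neutral) abstracts the formyl hydrogen, and the acyl radical adds to 11 (Giese addition) to give keto-malonate 12, which is isolated. Separate malonate alkylation (Cs2CO3, NaI, DMF, 25 °C) then closes ring B, and the route is rejoined at 13. This fallback makes no compound that is missing from the compound list (entry F0).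

2. Step 2 (proposed new method). Protonation of the rhodium ester enolate may outrun the aldol addition and give the open keto ester, or enantiofacial control with the enoate may be poor. The fallback builds ring C from a preformed cyclopentenone by a three-component coupling. It does not set out from a numbered compound (it replaces 1–5 and starts from commercial phenylacetylene and cyclopent-2-en-1-one). Hydrozirconation of phenylacetylene with Cp2Zr(H)Cl gives (E)-2-phenylethenylzirconocene chloride F1. Asymmetric 1,4-addition to cyclopent-2-en-1-one catalysed by [Rh(cod)(MeCN)2]BF4/BINAP, with trapping of the zirconium enolate by monomeric formaldehyde, should give the trans ketol (2S,3R)-2-(hydroxymethyl)-3-[(E)-2-phenylethenyl]cyclopentan-1-one F2. MeLi/CeCl3 should then add to the ketone anti to the adjacent CH2OH group, and the route is rejoined at diol 6.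

3. Step 11. Deprotonation may occur at the isovaleryl CH2 instead of the acetyl CH3 and lead to a regioisomeric ring, or the polyanion may fail to attack the hindered lactone carbonyl. The fallback reverses the order of the two ring A bond formations and sets out from lactone acid 16 (steps 10 and 11 are replaced). The dianion of 17 (LiN(iPr)2, THF; terminal CH3 carbanion) opens the lactone of the lithium carboxylate of 16, whose carboxylate is inert, and forms C2′–C3′ first to give the ring-opened triketo acid F3. Esterification with Me3SiCHN2 gives the triketo methyl ester F4. Claisen cyclisation of the central diketone carbon onto the ester (Mg(OMe)2 or NaOMe, MeOH), the biomimetic polyketide-type closure, then rejoins the route at 20.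

**Further compounds**

F0 | step 7 | none | none
F1 | step 2 | (E)-2-phenylethenylzirconocene chloride | Cl[Zr](/C=C/c1ccccc1)(C1C=CC=C1)C1C=CC=C1
F2 | step 2 | (2S,3R)-2-(hydroxymethyl)-3-[(E)-2-phenylethenyl]cyclopentan-1-one | OC[C@@H]1[C@H](CCC1=O)/C=C/c1ccccc1
F3 | step 11 | triketo acid: (1S,3aS,4R,7aR)-1,4-dihydroxy-1,4-dimethyl-6-(7-methyl-3,5-dioxooctanoyl)-octahydroindene-6-carboxylic acid (acyl group cis to 4-OH) | CC(C)CC(=O)CC(=O)CC(=O)[C@@]2(C[C@@H]3[C@H](CC[C@]3(C)O)[C@](C)(O)C2)C(O)=O
F4 | step 11 | methyl ester of triketo acid F3 | CC(C)CC(=O)CC(=O)CC(=O)[C@@]2(C[C@@H]3[C@H](CC[C@]3(C)O)[C@](C)(O)C2)C(=O)OC
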